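**Retrosynthetic overview**

- The route rests on the aryl ketone: chain carbon C1 (C=O) is bonded to benzene carbon C1', which lies between the oxygen-bearing ring carbons C2' and C6' (OMe on C4'). The C2' oxygen can therefore be the hydroxyl oxygen of the C18 acid itself, and the C1–C1' and C2'–O bonds are cut together back to a 3-alkoxy-5-methoxybenzyne and the 9-silyloxy C18 acid.
- The C18 acid is cut at C12=C13 (Z-selective Wittig with a hexenyl ylide), C10=C11 (formylmethylene Wittig on a C10 aldehyde), C6=C7 (alkyne semihydrogenation) and C7–C8 (acetylide opening of (R)-trityl glycidyl ether, which supplies C9 with R configuration).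
- The aryne precursor comes from 5-methoxyresorcinol by mono-acetalisation, carbamate-directed ortho-silylation and triflation.
- No ring is formed: the benzene ring is bought. The end game removes the aryl methoxymethyl ether without acid and then the C9 silyl ether with buffered fluoride.

Key step: step 16

Remark: chain carbons are numbered C1–C18 from the ketone carbon and ring carbons C1'–C6' from the acylated carbon. (R)-Trityl glycidyl ether is used in place of a silyl glycidyl ether because a trityl group cannot shift to the neighbouring alkoxide during the strongly basic epoxide opening; it is assumed to be commercially available, as is (triphenylphosphoranylidene)acetaldehyde.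

**Aryne precursor**

Step 1
Reactants: 1 5-methoxyresorcinol
Product: 2 3-methoxy-5-(methoxymethoxy)phenol
Conditions: NaH (1.0 equiv), DMF, 0 °C; MOMCl (1.0 equiv), 0 °C to rt
Reagents that add atoms: chloromethyl methyl ether, COCCl
Why: Williamson-type O-alkylation of the mono-phenoxide; the two hydroxyls of 1 are equivalent, so one equivalent of base and chloride should give mainly the mono-ether, which is separated from diol and bis-ether by chromatography.

Step 2
Reactants: 2 3-methoxy-5-(methoxymethoxy)phenol
Product: 3 3-methoxy-5-(methoxymethoxy)phenyl propan-2-ylcarbamate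
Conditions: i-PrNCO, Et3N (cat.), CH2Cl2, rt
Reagents that add atoms: 2-isocyanatopropane, CC(C)N=C=O
Why: Base-catalysed addition of the phenol to the isocyanate (carbamoylation) installs a strong ortho-directing group that can later be removed without acid.

Step 3
Reactants: 3 3-methoxy-5-(methoxymethoxy)phenyl propan-2-ylcarbamate
Product: 7 5-methoxy-3-(methoxymethoxy)-2-(trimethylsilyl)phenyl propan-2-ylcarbamate, via N-silyl carbamate 4 (not isolated), via ortho-lithiated N-silyl carbamate 5 (not isolated), via doubly silylated carbamate 6 (not isolated)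
Conditions: Me3SiOTf, TMEDA, Et2O, rt; then n-BuLi, TMEDA, −78 °C; Me3SiCl, −78 °C to rt; aq. NH4Cl
Reagents that add atoms: chlorotrimethylsilane, C[Si](C)(C)Cl (ring silyl group of 7); in intermediates only: trimethylsilyl trifluoromethanesulfonate, C[Si](C)(C)OS(=O)(=O)C(F)(F)F (N-silyl group of 4 to 6) and butyllithium, [Li]CCCC (lithium of 5)
Why: Directed ortho-metalation: the carbamate, N-silylated in the flask, directs lithiation to an ortho carbon, and of the two ortho carbons the one also flanked by the chelating methoxymethoxy group should be preferred over the one flanked by methoxy, so that Me3SiCl places silicon between the carbamate and acetal oxygens; the N-silyl group is lost on aqueous work-up.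

Step 4
Reactants: 7 5-methoxy-3-(methoxymethoxy)-2-(trimethylsilyl)phenyl propan-2-ylcarbamate
Product: 9 5-methoxy-3-(methoxymethoxy)-2-(trimethylsilyl)phenyl trifluoromethanesulfonate, via ortho-silyl phenol 8 (not isolated)
Conditions: DBU, Et2NH, MeCN, 40 °C; then PhNTf2, rt
Reagents that add atoms: N-phenylbis(trifluoromethanesulfonimide), O=S(=O)(N(c1ccccc1)S(=O)(=O)C(F)(F)F)C(F)(F)F
Why: The amidine base releases the phenoxide by E1cB loss of isopropyl isocyanate (trapped by Et2NH as a urea) and the phenoxide is sulfonylated in the same flask, so the electron-rich arylsilane never meets an acid that could protodesilylate it.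

**Phosphonium salt**

Step 5
Reactants: 10 (Z)-hex-3-en-1-ol
Product: 11 (Z)-1-iodohex-3-ene
Conditions: I2, PPh3, imidazole, CH2Cl2, 0 °C to rt
Reagents that add atoms: iodine, II
Why: Appel-type iodination of a primary alcohol (oxyphosphonium activation, then SN2 by iodide) leaves the Z alkene untouched.

Step 6
Reactants: 11 (Z)-1-iodohex-3-ene
Product: 12 [(Z)-hex-3-en-1-yl]triphenylphosphonium iodide
Conditions: PPh3, MeCN, 80 °C
Reagents that add atoms: triphenylphosphine, c1ccc(cc1)P(c1ccccc1)c1ccccc1
Why: SN2 quaternisation of triphenylphosphine by the primary iodide gives the salt needed for the Z-selective Wittig reaction.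

**Silylated C18 acid**

Step 7
Reactants: 13 hept-6-ynoic acid; 14 (R)-trityl glycidyl ether
Product: 16 (9R)-9-hydroxy-10-(triphenylmethoxy)dec-6-ynoic acid, via dilithium acetylide carboxylate 15 (not isolated)
Conditions: n-BuLi (2 equiv per 13), THF/DMPU, −78 to 0 °C; then 14, 0 °C to rt; aq. NH4Cl, then dilute HCl to pH 4, 0 °C
Reagents that add atoms: butyllithium, [Li]CCCC (lithium of intermediate 15 only; no reagent atom other than hydrogen stays in 16)
Why: The carboxylate/acetylide dianion opens the monosubstituted epoxide at its unsubstituted carbon through the acetylide carbon (SN2 epoxide opening by a lithium acetylide in a dipolar cosolvent), which forms C7–C8; the stereocenter of 14 is not attacked and becomes C9 with R configuration.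

Step 8
Reactants: 16 (9R)-9-hydroxy-10-(triphenylmethoxy)dec-6-ynoic acid
Product: 17 methyl (9R)-9-hydroxy-10-(triphenylmethoxy)dec-6-ynoate
Conditions: MeI, K2CO3, DMF, rt
Reagents that add atoms: iodomethane, CI
Why: SN2 O-alkylation of the carboxylate under conditions too weakly basic to alkylate the secondary alcohol.

Step 9
Reactants: 17 methyl (9R)-9-hydroxy-10-(triphenylmethoxy)dec-6-ynoate
Product: 18 methyl (9R)-9-(triisopropylsilyloxy)-10-(triphenylmethoxy)dec-6-ynoate
Conditions: i-Pr3SiOTf, 2,6-lutidine, CH2Cl2, 0 °C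
Reagents that add atoms: triisopropylsilyl trifluoromethanesulfonate, CC(C)[Si](C(C)C)(C(C)C)OS(=O)(=O)C(F)(F)F
Why: Silyl triflate silylation of the secondary alcohol buffered by a hindered pyridine; the bulky silyl group is chosen to survive ylide, hydroxide and hot CsF later.

Step 10
Reactants: 18 methyl (9R)-9-(triisopropylsilyloxy)-10-(triphenylmethoxy)dec-6-ynoate
Product: 19 methyl (6Z,9R)-9-(triisopropylsilyloxy)-10-(triphenylmethoxy)dec-6-enoate
Conditions: H2 (1 atm), Pd/CaCO3 poisoned with Pb(OAc)2, quinoline, EtOAc, rt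
Reagents that add atoms: none
Why: Lindlar semihydrogenation adds H2 syn to the internal alkyne and stops at the 6Z alkene; no other reducible group is present at this stage.

Step 11
Reactants: 19 methyl (6Z,9R)-9-(triisopropylsilyloxy)-10-(triphenylmethoxy)dec-6-enoate
Product: 20 methyl (6Z,9R)-10-hydroxy-9-(triisopropylsilyloxy)dec-6-enoate
Conditions: TsOH·H2O (cat.), MeOH/CH2Cl2, 0 °C to rt
Reagents that add atoms: none
Why: Acid-catalysed methanolysis of the trityl ether through the trityl cation (trapped by methanol) is much faster than cleavage of a secondary triisopropylsilyl ether.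

Step 12
Reactants: 20 methyl (6Z,9R)-10-hydroxy-9-(triisopropylsilyloxy)dec-6-enoate
Product: 21 methyl (6Z,9R)-10-oxo-9-(triisopropylsilyloxy)dec-6-enoate
Conditions: Dess–Martin periodinane, NaHCO3, CH2Cl2, 0 °C to rt
Reagents that add atoms: none
Why: Dess–Martin oxidation of the primary alcohol under buffered, non-basic conditions should give the α-silyloxy aldehyde without epimerisation at C9; it is used at once.

Step 13
Reactants: 21 methyl (6Z,9R)-10-oxo-9-(triisopropylsilyloxy)dec-6-enoate
Product: 22 methyl (6Z,9R,10E)-12-oxo-9-(triisopropylsilyloxy)dodeca-6,10-dienoate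
Conditions: Ph3P=CHCHO, toluene, 80 °C
Reagents that add atoms: (triphenylphosphoranylidene)acetaldehyde, O=CC=P(c1ccccc1)(c1ccccc1)c1ccccc1
Why: Wittig reaction with the stabilised formylmethylene ylide gives the E enal (C10=C11); the neutral ylide is not basic enough to epimerise C9 and reacts faster with the saturated aldehyde than with the enal it forms.

Step 14
Reactants: 22 methyl (6Z,9R,10E)-12-oxo-9-(triisopropylsilyloxy)dodeca-6,10-dienoate; 12 [(Z)-hex-3-en-1-yl]triphenylphosphonium iodide
Product: 24 methyl (6Z,9R,10E,12Z,15Z)-9-(triisopropylsilyloxy)octadeca-6,10,12,15-tetraenoate, via hexenylidene phosphorane 23 (not isolated)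
Conditions: 12, NaN(SiMe3)2, THF, −78 °C; then 22, −78 to 0 °C
Reagents that add atoms: none
Why: Wittig reaction of a non-stabilised ylide made with a sodium base (lithium-free) proceeds under kinetic control through the cis oxaphosphetane and should give the 12Z alkene; the 10E and 15Z alkenes are carried in unchanged and the methyl ester is inert to the ylide at low temperature.

Step 15
Reactants: 24 methyl (6Z,9R,10E,12Z,15Z)-9-(triisopropylsilyloxy)octadeca-6,10,12,15-tetraenoate
Product: 25 (6Z,9R,10E,12Z,15Z)-9-(triisopropylsilyloxy)octadeca-6,10,12,15-tetraenoic acid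
Conditions: LiOH, THF/MeOH/H2O, 0 °C to rt; then dilute HCl to pH 4, 0 °C
Reagents that add atoms: lithium hydroxide, [Li+].[OH-]
Why: Saponification (BAc2 ester hydrolysis); the silyl ether and the polyene are stable to aqueous hydroxide and the acid is set free at pH 4 in the cold.

**Key step and end game**

Step 16
Reactants: 25 (6Z,9R,10E,12Z,15Z)-9-(triisopropylsilyloxy)octadeca-6,10,12,15-tetraenoic acid; 9 5-methoxy-3-(methoxymethoxy)-2-(trimethylsilyl)phenyl trifluoromethanesulfonate
Product: 29 (6Z,9R,10E,12Z,15Z)-1-[2-hydroxy-4-methoxy-6-(methoxymethoxy)phenyl]-9-(triisopropylsilyloxy)octadeca-6,10,12,15-tetraen-1-one, via cesium carboxylate 26 (not isolated), via aryne 27 (not isolated), via aryl anion 28 (not isolated)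
Conditions: 9 (1.5 equiv), CsF (4 equiv), THF, sealed tube, 110 °C, argon; aq. NH4Cl
Reagents that add atoms: cesium fluoride, [Cs+].[F-] (cesium of intermediates 26 and 28 only; no reagent atom other than hydrogen stays in 29)
Why: Fluoride attacks the silicon of 9 and triflate leaves, releasing aryne 27 slowly because CsF is barely soluble in THF; cesium carboxylate 26 adds through oxygen to the aryne carbon remote from the methoxymethoxy group (the former C–OTf carbon), since the inductively withdrawing alkoxy group distorts the triple bond and stabilises negative charge on the adjacent carbon. Aryl anion 28 therefore lies between the acyloxy and acetal oxygens and attacks the neighbouring ester carbonyl through a four-membered tetrahedral intermediate that opens to the ketone phenoxide, so the aryl C–O bond and the aryl–C1 bond form in one operation and work-up gives 29. The closest known reaction type is the fluoride-induced insertion of arynes into the C–O bond of carboxylic acids, which gives ortho-hydroxyaryl ketones on heating. No ring is closed and no stereocenter is formed; C9 and the four alkene geometries are only carried through. The step needs regioselective aryne capture, secured by the alkoxy group beside the triple bond and hardly opposed by the remote methoxy group, and chemoselectivity for the anionic carboxylate over ene or cycloaddition reactions of the olefins, secured by the low stationary aryne concentration and the absence of any Lewis acid. Acyl shift must also outrun protonation of 28, which is why the mixture is heated and kept free of other proton sources.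

Step 17
Reactants: 29 (6Z,9R,10E,12Z,15Z)-1-[2-hydroxy-4-methoxy-6-(methoxymethoxy)phenyl]-9-(triisopropylsilyloxy)octadeca-6,10,12,15-tetraen-1-one
Product: 31 (6Z,9R,10E,12Z,15Z)-1-(2,6-dihydroxy-4-methoxyphenyl)-9-(triisopropylsilyloxy)octadeca-6,10,12,15-tetraen-1-one, via bis(trimethylsilyl) ether 30 (not isolated)
Conditions: Me3SiOTf, 2,2'-bipyridyl, CH2Cl2, 0 °C to rt; then H2O, rt
Reagents that add atoms: trimethylsilyl trifluoromethanesulfonate, C[Si](C)(C)OS(=O)(=O)C(F)(F)F (silyl groups of intermediate 30 only; no reagent atom other than hydrogen stays in 31)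
Why: Silyl triflate cleavage of the aryl methoxymethyl acetal in the presence of 2,2'-bipyridyl converts it to the aryl silyl ether and a methoxymethyl-bipyridinium salt without free Brønsted or strong Lewis acid, so the C9 dienyl silyl ether should not ionise; water then hydrolyses both aryl silyl ethers.

Step 18
Reactants: 31 (6Z,9R,10E,12Z,15Z)-1-(2,6-dihydroxy-4-methoxyphenyl)-9-(triisopropylsilyloxy)octadeca-6,10,12,15-tetraen-1-one
Product: 32 (6Z,9R,10E,12Z,15Z)-1-(2,6-dihydroxy-4-methoxyphenyl)-9-hydroxyoctadeca-6,10,12,15-tetraen-1-one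
Conditions: Bu4NF, AcOH, THF, 0 °C to rt
Reagents that add atoms: none
Why: Fluoride-induced desilylation buffered with acetic acid cleaves the Si–O bond only, so the C9–O bond and the R configuration are untouched and the polyene is not exposed to strongly basic fluoride.

**Compound list**

1 | 5-methoxyresorcinol (5-methoxybenzene-1,3-diol) | COc1cc(O)cc(O)c1 | starting material
2 | 3-methoxy-5-(methoxymethoxy)phenol | COCOc1cc(O)cc(OC)c1 | intermediate
3 | 3-methoxy-5-(methoxymethoxy)phenyl propan-2-ylcarbamate | COCOc1cc(OC)cc(OC(=O)NC(C)C)c1 | intermediate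
4 | 3-methoxy-5-(methoxymethoxy)phenyl propan-2-yl(trimethylsilyl)carbamate | COCOc1cc(OC)cc(OC(=O)N(C(C)C)[Si](C)(C)C)c1 | intermediate (not isolated)
5 | {4-methoxy-2-(methoxymethoxy)-6-[propan-2-yl(trimethylsilyl)carbamoyloxy]phenyl}lithium | COCOc1cc(OC)cc(OC(=O)N(C(C)C)[Si](C)(C)C)c1[Li] | intermediate (not isolated)
6 | 5-methoxy-3-(methoxymethoxy)-2-(trimethylsilyl)phenyl propan-2-yl(trimethylsilyl)carbamate | COCOc1cc(OC)cc(OC(=O)N(C(C)C)[Si](C)(C)C)c1[Si](C)(C)C | intermediate (not isolated)
7 | 5-methoxy-3-(methoxymethoxy)-2-(trimethylsilyl)phenyl propan-2-ylcarbamate | COCOc1cc(OC)cc(OC(=O)NC(C)C)c1[Si](C)(C)C | intermediate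
8 | 5-methoxy-3-(methoxymethoxy)-2-(trimethylsilyl)phenol | COCOc1cc(OC)cc(O)c1[Si](C)(C)C | intermediate (not isolated)
9 | 5-methoxy-3-(methoxymethoxy)-2-(trimethylsilyl)phenyl trifluoromethanesulfonate | COCOc1cc(OC)cc(OS(=O)(=O)C(F)(F)F)c1[Si](C)(C)C | intermediate
10 | (Z)-hex-3-en-1-ol | CC/C=C\CCO | starting material
11 | (Z)-1-iodohex-3-ene | CC/C=C\CCI | intermediate
12 | [(Z)-hex-3-en-1-yl]triphenylphosphonium iodide | CC/C=C\CC[P+](c1ccccc1)(c1ccccc1)c1ccccc1.[I-] | intermediate
13 | hept-6-ynoic acid | C#CCCCCC(=O)O | starting material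
14 | (R)-trityl glycidyl ether, (2R)-2-[(triphenylmethoxy)methyl]oxirane | C(c1ccccc1)(c1ccccc1)(c1ccccc1)OC[C@H]1CO1 | starting material
15 | dilithium hept-6-yn-7-ide-1-oate | [Li+].[Li+].[C-]#CCCCCC(=O)[O-] | intermediate (not isolated)
16 | (9R)-9-hydroxy-10-(triphenylmethoxy)dec-6-ynoic acid | OC(=O)CCCCC#CC[C@@H](O)COC(c1ccccc1)(c1ccccc1)c1ccccc1 | intermediate
17 | methyl (9R)-9-hydroxy-10-(triphenylmethoxy)dec-6-ynoate | COC(=O)CCCCC#CC[C@@H](O)COC(c1ccccc1)(c1ccccc1)c1ccccc1 | intermediate
18 | methyl (9R)-9-(triisopropylsilyloxy)-10-(triphenylmethoxy)dec-6-ynoate | COC(=O)CCCCC#CC[C@@H](O[Si](C(C)C)(C(C)C)C(C)C)COC(c1ccccc1)(c1ccccc1)c1ccccc1 | intermediate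
19 | methyl (6Z,9R)-9-(triisopropylsilyloxy)-10-(triphenylmethoxy)dec-6-enoate | COC(=O)CCCC/C=C\C[C@@H](O[Si](C(C)C)(C(C)C)C(C)C)COC(c1ccccc1)(c1ccccc1)c1ccccc1 | intermediate
20 | methyl (6Z,9R)-10-hydroxy-9-(triisopropylsilyloxy)dec-6-enoate | COC(=O)CCCC/C=C\C[C@@H](O[Si](C(C)C)(C(C)C)C(C)C)CO | intermediate
21 | methyl (6Z,9R)-10-oxo-9-(triisopropylsilyloxy)dec-6-enoate | COC(=O)CCCC/C=C\C[C@@H](O[Si](C(C)C)(C(C)C)C(C)C)C=O | intermediate
22 | methyl (6Z,9R,10E)-12-oxo-9-(triisopropylsilyloxy)dodeca-6,10-dienoate | COC(=O)CCCC/C=C\C[C@@H](O[Si](C(C)C)(C(C)C)C(C)C)/C=C/C=O | intermediate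
23 | [(Z)-hex-3-en-1-ylidene]triphenylphosphorane | CC/C=C\CC=P(c1ccccc1)(c1ccccc1)c1ccccc1 | intermediate (not isolated)
24 | methyl (6Z,9R,10E,12Z,15Z)-9-(triisopropylsilyloxy)octadeca-6,10,12,15-tetraenoate | CC/C=C\C/C=C\C=C\[C@H](O[Si](C(C)C)(C(C)C)C(C)C)C/C=C\CCCCC(=O)OC | intermediate
25 | (6Z,9R,10E,12Z,15Z)-9-(triisopropylsilyloxy)octadeca-6,10,12,15-tetraenoic acid | CC/C=C\C/C=C\C=C\[C@H](O[Si](C(C)C)(C(C)C)C(C)C)C/C=C\CCCCC(=O)O | intermediate
26 | cesium (6Z,9R,10E,12Z,15Z)-9-(triisopropylsilyloxy)octadeca-6,10,12,15-tetraenoate | CC/C=C\C/C=C\C=C\[C@H](O[Si](C(C)C)(C(C)C)C(C)C)C/C=C\CCCCC(=O)[O-].[Cs+] | intermediate (not isolated)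
27 | 3-methoxy-5-(methoxymethoxy)benzyne (5-methoxy-3-(methoxymethoxy)cyclohexa-1,3-dien-5-yne) | COCOC1=CC(OC)=CC#C1 | intermediate (not isolated)
28 | cesium 2-acyloxy-4-methoxy-6-(methoxymethoxy)benzen-1-ide (acyl = the C18 chain of 25) | CC/C=C\C/C=C\C=C\[C@H](O[Si](C(C)C)(C(C)C)C(C)C)C/C=C\CCCCC(=O)Oc1cc(OC)cc(OCOC)[c-]1.[Cs+] | intermediate (not isolated)
29 | (6Z,9R,10E,12Z,15Z)-1-[2-hydroxy-4-methoxy-6-(methoxymethoxy)phenyl]-9-(triisopropylsilyloxy)octadeca-6,10,12,15-tetraen-1-one | CC/C=C\C/C=C\C=C\[C@H](O[Si](C(C)C)(C(C)C)C(C)C)C/C=C\CCCCC(=O)c1c(O)cc(OC)cc1OCOC | intermediate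
30 | (6Z,9R,10E,12Z,15Z)-1-[4-methoxy-2,6-bis(trimethylsilyloxy)phenyl]-9-(triisopropylsilyloxy)octadeca-6,10,12,15-tetraen-1-one | CC/C=C\C/C=C\C=C\[C@H](O[Si](C(C)C)(C(C)C)C(C)C)C/C=C\CCCCC(=O)c1c(O[Si](C)(C)C)cc(OC)cc1O[Si](C)(C)C | intermediate (not isolated)
31 | (6Z,9R,10E,12Z,15Z)-1-(2,6-dihydroxy-4-methoxyphenyl)-9-(triisopropylsilyloxy)octadeca-6,10,12,15-tetraen-1-one | CC/C=C\C/C=C\C=C\[C@H](O[Si](C(C)C)(C(C)C)C(C)C)C/C=C\CCCCC(=O)c1c(O)cc(OC)cc1O | intermediate
32 | (6Z,9R,10E,12Z,15Z)-1-(2,6-dihydroxy-4-methoxyphenyl)-9-hydroxyoctadeca-6,10,12,15-tetraen-1-one | CC/C=C\C/C=C\C=C\[C@H](O)C/C=C\CCCCC(=O)c1c(O)cc(OC)cc1O | target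

**Step count**

Total: 18 steps. Longest linear sequence: 12 steps (steps 7 to 18, from hept-6-ynoic acid 13 and epoxide 14).

**Steps most likely to fail**

Step 16 (aryne insertion). Aryl anion 28 may be protonated before the acyl shift, so that only O-arylation occurs. The aryne may also be consumed by ene or cycloaddition reactions with the chain olefins or by the product phenoxide. Prolonged heating may cause a 1,5-hydrogen shift from C14 across the 12Z alkene or loss of the silyl ether. The fallback makes the same aryl–C1 bond by acylation of an ortho-lithiated arene; it sets out from acid 25 and phenol 1 and comes back at 31. Acid 25 is condensed with MeNH(OMe)·HCl (EDC·HCl, i-Pr2NEt, CH2Cl2) to (6Z,9R,10E,12Z,15Z)-N-methoxy-N-methyl-9-(triisopropylsilyloxy)octadeca-6,10,12,15-tetraenamide F1. Phenol 1 is converted with NaH and excess MOMCl into 1-methoxy-3,5-bis(methoxymethoxy)benzene F2, which n-BuLi (THF, 0 °C) lithiates between the two acetal oxygens to [4-methoxy-2,6-bis(methoxymethoxy)phenyl]lithium F3. Addition of F1 to F3 at −78 °C should give (6Z,9R,10E,12Z,15Z)-1-[4-methoxy-2,6-bis(methoxymethoxy)phenyl]-9-(triisopropylsilyloxy)octadeca-6,10,12,15-tetraen-1-one F4, and Me3SiOTf/2,2'-bipyridyl followed by water removes both acetals to reach 31.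

Step 17 (acetal cleavage). The silyl triflate may ionise the C9 dienyl silyl ether, leading to allylic transposition, elimination or geometric isomerisation of the 10E,12Z-diene. The fallback replaces the methoxymethyl group by a fluoride-labile acetal, so that no acetal cleavage by an electrophile is needed; it sets out from 1 (and uses 25) and comes back at 32. Steps 1 to 4 are run with 2-(trimethylsilyl)ethoxymethyl chloride in place of MOMCl to give, in turn, 3-methoxy-5-{[2-(trimethylsilyl)ethoxy]methoxy}phenol F5, 3-methoxy-5-{[2-(trimethylsilyl)ethoxy]methoxy}phenyl propan-2-ylcarbamate F6, 5-methoxy-3-{[2-(trimethylsilyl)ethoxy]methoxy}-2-(trimethylsilyl)phenyl propan-2-ylcarbamate F7 and 5-methoxy-3-{[2-(trimethylsilyl)ethoxy]methoxy}-2-(trimethylsilyl)phenyl trifluoromethanesulfonate F8. Reaction of F8 with 25 under the conditions of step 16 (CsF is almost insoluble in THF, so the alkylsilane of the acetal should survive) gives (6Z,9R,10E,12Z,15Z)-1-(2-hydroxy-4-methoxy-6-{[2-(trimethylsilyl)ethoxy]methoxy}phenyl)-9-(triisopropylsilyloxy)octadeca-6,10,12,15-tetraen-1-one F9. Excess Bu4NF in THF/DMPU at 45 °C then fragments the acetal by attack at silicon and removes the C9 silyl group in the same operation, giving 32.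

Step 3 (ortho-silylation). Lithiation may occur in part at the other ortho carbon, between the carbamate and methoxy oxygens, which would lead to the regioisomeric aryne; the silyl triflate used for N-silylation may also attack the acetal. The fallback places the silyl group by a halogen–lithium exchange and 1,3 O-to-C silyl shift from a bromide whose position is fixed by symmetry; it sets out from 1 and comes back at 9. The bis-acetal 1-methoxy-3,5-bis(methoxymethoxy)benzene F2 (made from 1 as in the first fallback) is lithiated with n-BuLi between the two acetal oxygens and quenched with BrCCl2CCl2Br to give 2-bromo-5-methoxy-1,3-bis(methoxymethoxy)benzene F10. One acetal is removed by methanolysis stopped at partial conversion (cat. HCl, MeOH, 0 °C, recovered F10 recycled) to give 2-bromo-5-methoxy-3-(methoxymethoxy)phenol F11. Silylation with (Me3Si)2NH in THF at reflux gives [2-bromo-5-methoxy-3-(methoxymethoxy)phenoxy]trimethylsilane F12. n-BuLi (THF, −78 °C) then effects bromine–lithium exchange and silyl migration from oxygen to carbon, giving the lithium salt of phenol 8, which Tf2O converts in the same flask into 9.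

**Further compounds**

F1 | step 16 | (6Z,9R,10E,12Z,15Z)-N-methoxy-N-methyl-9-(triisopropylsilyloxy)octadeca-6,10,12,15-tetraenamide | CC/C=C\C/C=C\C=C\[C@H](O[Si](C(C)C)(C(C)C)C(C)C)C/C=C\CCCCC(=O)N(C)OC
F2 | step 16 | 1-methoxy-3,5-bis(methoxymethoxy)benzene | COCOc1cc(OC)cc(OCOC)c1
F3 | step 16 | [4-methoxy-2,6-bis(methoxymethoxy)phenyl]lithium | [Li]c1c(OCOC)cc(OC)cc1OCOC
F4 | step 16 | (6Z,9R,10E,12Z,15Z)-1-[4-methoxy-2,6-bis(methoxymethoxy)phenyl]-9-(triisopropylsilyloxy)octadeca-6,10,12,15-tetraen-1-one | CC/C=C\C/C=C\C=C\[C@H](O[Si](C(C)C)(C(C)C)C(C)C)C/C=C\CCCCC(=O)c1c(OCOC)cc(OC)cc1OCOC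
F5 | step 17 | 3-methoxy-5-{[2-(trimethylsilyl)ethoxy]methoxy}phenol | COc1cc(O)cc(OCOCC[Si](C)(C)C)c1
F6 | step 17 | 3-methoxy-5-{[2-(trimethylsilyl)ethoxy]methoxy}phenyl propan-2-ylcarbamate | COc1cc(OC(=O)NC(C)C)cc(OCOCC[Si](C)(C)C)c1
F7 | step 17 | 5-methoxy-3-{[2-(trimethylsilyl)ethoxy]methoxy}-2-(trimethylsilyl)phenyl propan-2-ylcarbamate | COc1cc(OC(=O)NC(C)C)c([Si](C)(C)C)c(OCOCC[Si](C)(C)C)c1
F8 | step 17 | 5-methoxy-3-{[2-(trimethylsilyl)ethoxy]methoxy}-2-(trimethylsilyl)phenyl trifluoromethanesulfonate | COc1cc(OS(=O)(=O)C(F)(F)F)c([Si](C)(C)C)c(OCOCC[Si](C)(C)C)c1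
F9 | step 17 | (6Z,9R,10E,12Z,15Z)-1-(2-hydroxy-4-methoxy-6-{[2-(trimethylsilyl)ethoxy]methoxy}phenyl)-9-(triisopropylsilyloxy)octadeca-6,10,12,15-tetraen-1-one | CC/C=C\C/C=C\C=C\[C@H](O[Si](C(C)C)(C(C)C)C(C)C)C/C=C\CCCCC(=O)c1c(O)cc(OC)cc1OCOCC[Si](C)(C)C
F10 | step 3 | 2-bromo-5-methoxy-1,3-bis(methoxymethoxy)benzene | COCOc1cc(OC)cc(OCOC)c1Br
F11 | step 3 | 2-bromo-5-methoxy-3-(methoxymethoxy)phenol | COCOc1cc(OC)cc(O)c1Br
F12 | step 3 | [2-bromo-5-methoxy-3-(methoxymethoxy)phenoxy]trimethylsilane | COCOc1cc(OC)cc(O[Si](C)(C)C)c1Br
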